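## Retrosynthetic overview
1. 9 ⇒ 7. Both pyrrole C–N bonds are made last, from ammonia and the oxidatively opened furan of 7. The CH2OH carbon ends as the CHO by an internal redox shift, so no formylation step is needed.
2. 7 ⇒ 4 + 5. The C10–C11 bond of the chain comes from cross-metathesis and hydrogenation of a C10 and a C11 ω-alkene (10 + 11 − 2 = C19).
3. 4 ⇒ 1 + 2. The dianion of furfuryl alcohol is alkylated at C5.
4. Ring order: furan (bought) → transient 2H-pyran-3(6H)-one 8 → pyrrole, the only ring built, in the last step.

Assumption: the target has no stereocentre, so it is achiral and no enantiocontrol is needed. The chain is read as the nitrile carbon plus eighteen CH2 groups (C24H40N2O).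

## Route

Step 1
Reactants: 1 furfuryl alcohol; 2 10-bromodec-1-ene
Product: 4 [5-(dec-9-en-1-yl)furan-2-yl]methanol, via dilithiated furfuryl alcohol 3 (not isolated)
Conditions: 1 (1.2 equiv), n-BuLi (2.4 equiv), TMEDA, THF, −78 → 0 °C, 2 h; then 2 (1.0 equiv), 0 °C → rt, 16 h; H2O quench; Et3N-deactivated SiO2
Reagents that add atoms: n-BuLi, [Li]CCCC (supplies the Li of intermediate 3 only; none of its atoms remains in 4)
Why: The alkoxide forms first, the second n-BuLi removes the most acidic ring proton (α-H at C5), and the furyllithium carbon is far more nucleophilic than the lithium alkoxide, so SN2 on the primary bromide gives C-alkylation (heteroaryl lithiation/alkylation); no stereocentre is formed.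

Step 2
Reactants: 4 [5-(dec-9-en-1-yl)furan-2-yl]methanol; 5 undec-10-enenitrile (3 equiv)
Product: 7 19-[5-(hydroxymethyl)furan-2-yl]nonadecanenitrile, via cross-metathesis alkene 6 (not isolated)
Conditions: Hoveyda–Grubbs II (2 mol %), toluene, 45 °C, Ar sparge, 5 h; then H2 (20 bar), 60 °C, 16 h, same Ru and no base; chromatography
Reagents that add atoms: none
Why: Olefin cross-metathesis of two unhindered terminal alkenes is driven by loss of ethene and by the excess of the cheap nitrile, and in the tandem hydrogenation H2 turns the spent Ru carbene into a Ru hydride that saturates the C=C but, without base, leaves nitrile and furan alone; the E/Z ratio of 6 does not matter because the alkene is removed.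

Step 3
Reactants: 7 19-[5-(hydroxymethyl)furan-2-yl]nonadecanenitrile
Product: 9 mycalenitrile 14, 19-(5-formyl-1H-pyrrol-2-yl)nonadecanenitrile, via Achmatowicz pyranone 8 (not isolated)
Conditions: m-CPBA (1.0 equiv), CH2Cl2, 0 °C → rt, 2 h; then NH4OAc (10 equiv), MeOH, 40 °C, 12 h; aqueous work-up
Reagents that add atoms: ammonium acetate, CC(=O)[O-].[NH4+] (pyrrole N); m-CPBA, O=C(OO)c1cccc(Cl)c1 (one O of intermediate 8 only, lost again as water)
Why: Proposed new method: a one-pot oxidative O-to-N ring-atom exchange with internal redox relay, in which m-CPBA carries out a standard Achmatowicz oxidation of the 2,5-disubstituted furfuryl alcohol to hemiketal pyranone 8 (ring form of the (Z)-enedione HOCH2–CO–CH=CH–CO–R), NH3 condenses with the α-hydroxy ketone (first C–N bond), the α-hydroxy imine tautomerises to its enaminol (Heyns-type shift), the nitrogen closes 5-exo on the hemiketal carbon (second C–N bond), and loss of two waters aromatises the ring while the former CH2OH carbon ends as CHO; the closest known reaction types are the Achmatowicz rearrangement, the Paal–Knorr synthesis and the Maillard-type condensation of isolated dihydropyranones with primary amines to N-substituted 2-formylpyrroles, whereas ammonia as the nitrogen source (N–H pyrrole), a 6-alkyl hemiketal substrate and the telescoped furan-to-pyrrole format are, as far as I know, untested.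

## Compound list
1 | furfuryl alcohol (furan-2-ylmethanol) | OCc1ccco1 | starting material
2 | 10-bromodec-1-ene | C=CCCCCCCCCBr | starting material
3 | lithium (5-lithiofuran-2-yl)methanolate | [Li]OCc1ccc([Li])o1 | intermediate (not isolated)
4 | [5-(dec-9-en-1-yl)furan-2-yl]methanol | C=CCCCCCCCCc1ccc(CO)o1 | intermediate
5 | undec-10-enenitrile | C=CCCCCCCCCC#N | starting material
6 | 19-[5-(hydroxymethyl)furan-2-yl]nonadec-10-enenitrile, E/Z mixture | N#CCCCCCCCCC=CCCCCCCCCc1ccc(CO)o1 | intermediate (not isolated)
7 | 19-[5-(hydroxymethyl)furan-2-yl]nonadecanenitrile | N#CCCCCCCCCCCCCCCCCCCc1ccc(CO)o1 | intermediate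
8 | 6-(18-cyanooctadecyl)-6-hydroxy-2H-pyran-3(6H)-one, racemic labile hemiketal | N#CCCCCCCCCCCCCCCCCCCC1(O)C=CC(=O)CO1 | intermediate (not isolated)
9 | mycalenitrile 14, 19-(5-formyl-1H-pyrrol-2-yl)nonadecanenitrile (achiral) | N#CCCCCCCCCCCCCCCCCCCc1ccc(C=O)[nH]1 | target

Total step count: 3. Longest linear sequence: 3.

## Steps most likely to fail

**Step 3 (the new step).**
- Risks:
  - Six-ring closure after a Lobry de Bruyn-type shift could give a 6-alkylpyridin-3-ol.
  - Ammonia could add to the enedione (aza-Michael) and give oligomers.
  - Leftover peracid could oxidise the pyrrole.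
- Fallback (known chemistry): it sets out from 7 and comes back at 9. Compound 7 is oxidised with m-CPBA as above, but pyranone 8 is isolated. Compound 8 is then condensed with 2-(phenylsulfonyl)ethan-1-amine (NCCS(=O)(=O)c1ccccc1; Et3N, 1,4-dioxane, 70 °C). This is the established Maillard-type 2-formylpyrrole synthesis with a primary amine, and it gives 19-{5-formyl-1-[2-(phenylsulfonyl)ethyl]-1H-pyrrol-2-yl}nonadecanenitrile F5. DBU in THF at 50 °C then removes the N-substituent by retro-Michael (E1cB) elimination and gives 9.

**Step 2.**
- Risks:
  - The two alkenes give a statistical product mixture.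
  - Ru–H alkene migration before metathesis would give chain-shortened homologues that cannot be separated.
  - Nitrile coordination could slow the catalyst.
- Fallback: it sets out from 4 and comes back at 7. Compound 4 is treated with 9-BBN-H (2.2 equiv, THF, rt). The first equivalent is consumed by the OH group, and the product is the O-borylated B-alkyl borane F4. F4 is used directly in a Pd-catalysed alkyl–alkyl Suzuki coupling with commercial 9-bromononanenitrile (N#CCCCCCCCCBr; Pd(OAc)2/PCy3, K3PO4·H2O, THF, rt). Aqueous work-up frees the alcohol. The chain length is fixed as 10 + 8 CH2, with no alkene, no statistics and no hydrogenation.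

**Step 1.**
- Risks:
  - The second lithiation may be incomplete.
  - Some O-alkylation may occur.
  - The furfuryl alcohol product is acid-sensitive.
- Fallback: it sets out from 2 and comes back at 4, and it brings in the CH2OH carbon last. Commercial furan (c1ccoc1) is lithiated with n-BuLi in THF at 0 °C to 2-furyllithium F1. F1 is alkylated with 2 to give 2-(dec-9-en-1-yl)furan F2. F2 is lithiated at its only free α-position to 5-lithio-2-(dec-9-en-1-yl)furan F3. F3 is quenched with paraformaldehyde (C=O) and then water to give 4.

## Further compounds
F1 | step 1 | 2-furyllithium | [Li]c1ccco1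
F2 | step 1 | 2-(dec-9-en-1-yl)furan | C=CCCCCCCCCc1ccco1
F3 | step 1 | 5-lithio-2-(dec-9-en-1-yl)furan | C=CCCCCCCCCc1ccc([Li])o1
F4 | step 2 | 9-{10-[5-({(9-borabicyclo[3.3.1]nonan-9-yl)oxy}methyl)furan-2-yl]decyl}-9-borabicyclo[3.3.1]nonane | B1(CCCCCCCCCCc5ccc(COB3C4CCCC3CCC4)o5)C2CCCC1CCC2
F5 | step 3 | 19-{5-formyl-1-[2-(phenylsulfonyl)ethyl]-1H-pyrrol-2-yl}nonadecanenitrile | N#CCCCCCCCCCCCCCCCCCCc1ccc(C=O)n1CCS(=O)(=O)c2ccccc2
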